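## Retrosynthetic overview

1. The last bond made is the unhindered aliphatic ester between a "left acid" (ring B aroyl-O-CH(CH3)CH2CO2H) and a "right alcohol" (ring A carrying the free (R)-2-hydroxypropyl arm and a benzyl ester terminus). Desilylation and global hydrogenolysis follow.
2. Both hindered aroyl-O-CH(CH3)CH2CO2 units are made as Mitsunobu esters of (S)-pent-4-en-2-ol (inversion to R). The vinyl group is a masked carboxyl, unveiled by Lemieux–Johnson and Pinnick oxidation.
3. The key C–C bond is ArCH2–C(=O) of ring B. It is formed by a crossed, vinylogous Claisen condensation of the lithiated o-toluate ester with the Weinreb amide of (R)-3-silyloxybutanoic acid.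
4. The ring A arm comes from an aryl Grignard/CuI opening of (R)-propylene oxide. Its carboxyl comes from ring bromination, Br–Li exchange and CO2.
5. No ring is formed. Both benzene rings are bought (methyl orsellinate, 5-bromoresorcinol), and all four stereocentres, each (R), come from the chiral pool.

Assumption: both enantiomers of propylene oxide, methyl (R)-3-hydroxybutanoate, methyl orsellinate and 5-bromoresorcinol are taken as commercial in high ee.

## Route

Step 1
Reactants: 1 (S)-propylene oxide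
Product: 2 (S)-pent-4-en-2-ol
Conditions: CH2=CHMgBr (1.3 equiv), CuI (10 mol %), THF, -20 °C to 0 °C; aq NH4Cl
Reagents that add atoms: vinylmagnesium bromide, C=C[Mg]Br
Why: Copper-catalysed SN2 epoxide opening by the Grignard reagent occurs only at the unsubstituted CH2, so the C–O stereocentre of 1 passes unchanged into (S)-2.

Step 2
Reactants: 3 methyl orsellinate (methyl 2,4-dihydroxy-6-methylbenzoate)
Product: 4 methyl 2,4-bis(benzyloxy)-6-methylbenzoate
Conditions: BnBr (2.5 equiv), K2CO3 (3 equiv), DMF, 60 °C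
Reagents that add atoms: benzyl bromide, BrCc1ccccc1
Why: Williamson ether synthesis on both phenols (warm DMF for the chelated ortho-OH) installs groups that survive strong base, oxidants and fluoride and leave by hydrogenolysis at the end.

Step 3
Reactants: 4 methyl 2,4-bis(benzyloxy)-6-methylbenzoate
Product: 5 2,4-bis(benzyloxy)-6-methylbenzoic acid
Conditions: KOH (10 equiv), EtOH–H2O 4:1, reflux, 24 h; 1 M HCl, 0 °C
Reagents that add atoms: potassium hydroxide, [K+].[OH-]
Why: Forcing saponification is needed for the di-ortho-substituted ester and is safe here because nothing else in 4 is base-labile.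

Step 4
Reactants: 5 2,4-bis(benzyloxy)-6-methylbenzoic acid; 2 (S)-pent-4-en-2-ol
Product: 6 (R)-pent-4-en-2-yl 2,4-bis(benzyloxy)-6-methylbenzoate
Conditions: PPh3 (1.5 equiv), DIAD (1.5 equiv), THF, 0 °C to rt
Reagents that add atoms: none
Why: The Mitsunobu reaction activates the alcohol rather than the hindered carboxyl, so the carboxylate displaces by SN2 with clean inversion ((S)-alcohol to (R)-ester), and the homoallyl group is a base-stable mask of the later CH2CO2H.

Step 5
Reactants: 7 methyl (R)-3-hydroxybutanoate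
Product: 8 methyl (R)-3-(tert-butyldimethylsilyloxy)butanoate
Conditions: TBSCl (1.2 equiv), imidazole (2.5 equiv), DMF, rt
Reagents that add atoms: tert-butyldimethylsilyl chloride, CC(C)(C)[Si](C)(C)Cl
Why: Imidazole-mediated O-silylation protects the chiral-pool (R)-carbinol without touching the stereocentre.

Step 6
Reactants: 8 methyl (R)-3-(tert-butyldimethylsilyloxy)butanoate
Product: 9 (R)-3-(tert-butyldimethylsilyloxy)-N-methoxy-N-methylbutanamide
Conditions: MeNH(OMe)·HCl (1.5 equiv), i-PrMgCl (3.0 equiv), THF, -20 °C to 0 °C; aq NH4Cl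
Reagents that add atoms: N,O-dimethylhydroxylamine hydrochloride, CNOC.Cl
Why: Weinreb amide formation by aminolysis with the magnesium amide is fast at low temperature, which avoids beta-elimination of the silyloxy group.

Step 7
Reactants: 6 (R)-pent-4-en-2-yl 2,4-bis(benzyloxy)-6-methylbenzoate; 9 (R)-3-(tert-butyldimethylsilyloxy)-N-methoxy-N-methylbutanamide
Product: 12 (R)-pent-4-en-2-yl 2,4-bis(benzyloxy)-6-[(R)-4-(tert-butyldimethylsilyloxy)-2-oxopentyl]benzoate, via benzylic lithium dienolate 10 (not isolated), via tetrahedral lithium adduct 11 (not isolated)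
Conditions: LiN(i-Pr)2 (2.0 equiv, commercial solution), THF, -78 °C, 15 min; 9 (1.2 equiv), -78 °C, 30 min; aq NH4Cl at -78 °C
Reagents that add atoms: none
Why: The ortho-methyl group is vinylogously alpha to the ester, so its dienolate 10 is acylated by 9 in a crossed vinylogous Claisen condensation; chelated adduct 11 persists until the cold quench, which prevents over-addition and isocoumarin closure, and neither stereocentre is touched.

Step 8
Reactants: 12 (R)-pent-4-en-2-yl 2,4-bis(benzyloxy)-6-[(R)-4-(tert-butyldimethylsilyloxy)-2-oxopentyl]benzoate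
Product: 14 (R)-4-oxobutan-2-yl 2,4-bis(benzyloxy)-6-[(R)-4-(tert-butyldimethylsilyloxy)-2-oxopentyl]benzoate, via vicinal diol 13 (not isolated)
Conditions: OsO4 (2 mol %), NaIO4 (4 equiv), 2,6-lutidine (2 equiv), dioxane–H2O 3:1, rt; used crude
Reagents that add atoms: osmium tetroxide, O=[Os](=O)(=O)=O (delivers the oxygen); sodium periodate, [Na+].[O-]I(=O)(=O)=O (re-supplies it)
Why: Lemieux–Johnson oxidation attacks only the terminal alkene (unlike ozone, it spares the electron-rich rings), and the lutidine buffer keeps the beta-aroyloxy aldehyde from eliminating.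

Step 9
Reactants: 14 (R)-4-oxobutan-2-yl 2,4-bis(benzyloxy)-6-[(R)-4-(tert-butyldimethylsilyloxy)-2-oxopentyl]benzoate
Product: 15 (R)-3-{2,4-bis(benzyloxy)-6-[(R)-4-(tert-butyldimethylsilyloxy)-2-oxopentyl]benzoyloxy}butanoic acid
Conditions: NaClO2 (3 equiv), NaH2PO4 (3 equiv), 2-methyl-2-butene (20 equiv), t-BuOH–H2O 4:1, 0 °C to rt
Reagents that add atoms: sodium chlorite, [Na+].[O-]Cl=O
Why: Pinnick oxidation at about pH 4 converts the aldehyde to the acid without base, and the alkene scavenger removes HOCl before it can chlorinate the arene or the active methylene.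

Step 10
Reactants: 16 5-bromoresorcinol (5-bromobenzene-1,3-diol)
Product: 17 1,3-bis(benzyloxy)-5-bromobenzene
Conditions: BnBr (2.3 equiv), K2CO3 (3 equiv), DMF, 60 °C
Reagents that add atoms: benzyl bromide, BrCc1ccccc1
Why: Williamson ether synthesis gives the same phenol protection as in ring B, so one hydrogenolysis clears everything at the end.

Step 11
Reactants: 17 1,3-bis(benzyloxy)-5-bromobenzene; 18 (R)-propylene oxide
Product: 20 (R)-1-[3,5-bis(benzyloxy)phenyl]propan-2-ol, via aryl Grignard reagent 19 (not isolated)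
Conditions: Mg turnings (I2 crystal), THF, reflux; CuI (10 mol %), -30 °C; 18 (1.3 equiv), to 0 °C; aq NH4Cl
Reagents that add atoms: none
Why: Copper-catalysed Grignard opening of the epoxide at its CH2 terminus forms the aryl–CH2 bond and carries the (R)-carbinol centre over unchanged.

Step 12
Reactants: 20 (R)-1-[3,5-bis(benzyloxy)phenyl]propan-2-ol
Product: 21 (R)-[1-(3,5-bis(benzyloxy)phenyl)propan-2-yloxy](tert-butyl)dimethylsilane
Conditions: TBSCl (1.3 equiv), imidazole (2.5 equiv), DMF, rt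
Reagents that add atoms: tert-butyldimethylsilyl chloride, CC(C)(C)[Si](C)(C)Cl
Why: O-Silylation blocks the alcohol against n-BuLi and, later, against lactonisation onto the ring carboxyl.

Step 13
Reactants: 21 (R)-[1-(3,5-bis(benzyloxy)phenyl)propan-2-yloxy](tert-butyl)dimethylsilane
Product: 22 (R)-[1-(3,5-bis(benzyloxy)-2-bromophenyl)propan-2-yloxy](tert-butyl)dimethylsilane
Conditions: NBS (1.0 equiv), MeCN–CH2Cl2, -20 °C to 0 °C, dark
Reagents that add atoms: N-bromosuccinimide, O=C1CCC(=O)N1Br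
Why: Electrophilic aromatic bromination goes para to one benzyloxy group and ortho to the other (next to the side chain), because the position between the two benzyloxy groups is the more crowded one.

Step 14
Reactants: 22 (R)-[1-(3,5-bis(benzyloxy)-2-bromophenyl)propan-2-yloxy](tert-butyl)dimethylsilane
Product: 24 2,4-bis(benzyloxy)-6-[(R)-2-(tert-butyldimethylsilyloxy)propyl]benzoic acid, via aryllithium 23 (not isolated)
Conditions: n-BuLi (1.1 equiv), THF, -78 °C, 15 min; dry CO2 gas, -78 °C to 0 °C; 1 M HCl to pH 3–4, 0 °C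
Reagents that add atoms: carbon dioxide, O=C=O
Why: Bromine–lithium exchange is faster than any deprotonation at -78 °C, and carboxylation with the small electrophile CO2 gives the free acid directly, so no hindered ester has to be hydrolysed.

Step 15
Reactants: 24 2,4-bis(benzyloxy)-6-[(R)-2-(tert-butyldimethylsilyloxy)propyl]benzoic acid; 2 (S)-pent-4-en-2-ol
Product: 25 (R)-pent-4-en-2-yl 2,4-bis(benzyloxy)-6-[(R)-2-(tert-butyldimethylsilyloxy)propyl]benzoate
Conditions: PPh3 (1.5 equiv), DIAD (1.5 equiv), THF, 0 °C to rt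
Reagents that add atoms: none
Why: Mitsunobu esterification with inversion sets the (R)-ester centre and never activates the acyl carbon, so the neighbouring silyl ether cannot close to the dihydroisocoumarin.

Step 16
Reactants: 25 (R)-pent-4-en-2-yl 2,4-bis(benzyloxy)-6-[(R)-2-(tert-butyldimethylsilyloxy)propyl]benzoate
Product: 27 (R)-4-oxobutan-2-yl 2,4-bis(benzyloxy)-6-[(R)-2-(tert-butyldimethylsilyloxy)propyl]benzoate, via vicinal diol 26 (not isolated)
Conditions: OsO4 (2 mol %), NaIO4 (4 equiv), 2,6-lutidine (2 equiv), dioxane–H2O 3:1, rt; used crude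
Reagents that add atoms: osmium tetroxide, O=[Os](=O)(=O)=O (delivers the oxygen); sodium periodate, [Na+].[O-]I(=O)(=O)=O (re-supplies it)
Why: Lemieux–Johnson oxidation cleaves the only alkene under buffered conditions that leave the silyl ether, benzyl ethers and aroyl ester intact.

Step 17
Reactants: 27 (R)-4-oxobutan-2-yl 2,4-bis(benzyloxy)-6-[(R)-2-(tert-butyldimethylsilyloxy)propyl]benzoate
Product: 28 (R)-3-{2,4-bis(benzyloxy)-6-[(R)-2-(tert-butyldimethylsilyloxy)propyl]benzoyloxy}butanoic acid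
Conditions: NaClO2 (3 equiv), NaH2PO4 (3 equiv), 2-methyl-2-butene (20 equiv), t-BuOH–H2O 4:1, 0 °C to rt
Reagents that add atoms: sodium chlorite, [Na+].[O-]Cl=O
Why: Pinnick oxidation gives the acid under mildly acidic, scavenged conditions with no risk to the beta-aroyloxy stereocentre.

Step 18
Reactants: 28 (R)-3-{2,4-bis(benzyloxy)-6-[(R)-2-(tert-butyldimethylsilyloxy)propyl]benzoyloxy}butanoic acid
Product: 29 benzyl (R)-3-{2,4-bis(benzyloxy)-6-[(R)-2-(tert-butyldimethylsilyloxy)propyl]benzoyloxy}butanoate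
Conditions: BnBr (1.2 equiv), KHCO3 (1.5 equiv), DMF, rt
Reagents that add atoms: benzyl bromide, BrCc1ccccc1
Why: SN2 O-alkylation of the carboxylate needs only a bicarbonate base, too weak to cause E1cB loss of the aroyloxy group, and the benzyl ester leaves in the final hydrogenolysis.

Step 19
Reactants: 29 benzyl (R)-3-{2,4-bis(benzyloxy)-6-[(R)-2-(tert-butyldimethylsilyloxy)propyl]benzoyloxy}butanoate
Product: 30 benzyl (R)-3-{2,4-bis(benzyloxy)-6-[(R)-2-hydroxypropyl]benzoyloxy}butanoate
Conditions: HF·pyridine, extra pyridine, THF, 0 °C to rt (plastic vessel); used promptly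
Reagents that add atoms: none
Why: Fluoride-driven desilylation in a buffered, weakly acidic medium frees the alcohol without forming an alkoxide that could lactonise onto the neighbouring hindered aroyl ester.

Step 20
Reactants: 15 (R)-3-{2,4-bis(benzyloxy)-6-[(R)-4-(tert-butyldimethylsilyloxy)-2-oxopentyl]benzoyloxy}butanoic acid; 30 benzyl (R)-3-{2,4-bis(benzyloxy)-6-[(R)-2-hydroxypropyl]benzoyloxy}butanoate
Product: 31 fully protected tetraester: benzyl (R)-3-{2,4-bis(benzyloxy)-6-[(R)-2-({(R)-3-[2,4-bis(benzyloxy)-6-((R)-4-(tert-butyldimethylsilyloxy)-2-oxopentyl)benzoyloxy]butanoyl}oxy)propyl]benzoyloxy}butanoate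
Conditions: 15 (1.15 equiv), EDC·HCl (1.5 equiv), DMAP (0.3 equiv), CH2Cl2, 0 °C to rt
Reagents that add atoms: none
Why: Steglich esterification joins an unhindered aliphatic acid to a secondary alcohol with retention at the carbinol carbon, and low temperature with substoichiometric DMAP keeps beta-elimination and lactonisation slow.

Step 21
Reactants: 31 fully protected tetraester
Product: 32 penta-benzyl hydroxy ketone: benzyl (R)-3-{2,4-bis(benzyloxy)-6-[(R)-2-({(R)-3-[2,4-bis(benzyloxy)-6-((R)-4-hydroxy-2-oxopentyl)benzoyloxy]butanoyl}oxy)propyl]benzoyloxy}butanoate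
Conditions: HF·pyridine, extra pyridine, THF, 0 °C to rt
Reagents that add atoms: none
Why: Buffered fluoride desilylation liberates the beta-hydroxy ketone without the basic conditions that would dehydrate it or cleave the beta-acyloxy esters.

Step 22
Reactants: 32 penta-benzyl hydroxy ketone
Product: 33 target, (R,R,R,R)-tetraester acid as given
Conditions: H2 (1 atm), Pd/C (10 wt % Pd), EtOAc–EtOH 1:1, rt; filter through Celite
Reagents that add atoms: none
Why: Catalytic hydrogenolysis removes the four aryl benzyl ethers and the benzyl ester in one neutral operation, and the aliphatic ketone, the non-benzylic C–O ester bonds and all stereocentres are inert to it.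

## Compound list

1 | (S)-propylene oxide | C[C@H]1CO1 | starting material
2 | (S)-pent-4-en-2-ol | C[C@H](O)CC=C | intermediate
3 | methyl orsellinate | COC(=O)c1c(C)cc(O)cc1O | starting material
4 | methyl 2,4-bis(benzyloxy)-6-methylbenzoate | COC(=O)c1c(C)cc(OCc2ccccc2)cc1OCc1ccccc1 | intermediate
5 | 2,4-bis(benzyloxy)-6-methylbenzoic acid | OC(=O)c1c(C)cc(OCc2ccccc2)cc1OCc1ccccc1 | intermediate
6 | (R)-pent-4-en-2-yl 2,4-bis(benzyloxy)-6-methylbenzoate | C=CC[C@@H](C)OC(=O)c1c(C)cc(OCc2ccccc2)cc1OCc1ccccc1 | intermediate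
7 | methyl (R)-3-hydroxybutanoate | C[C@@H](O)CC(=O)OC | starting material
8 | methyl (R)-3-(tert-butyldimethylsilyloxy)butanoate | C[C@@H](O[Si](C)(C)C(C)(C)C)CC(=O)OC | intermediate
9 | (R)-3-(tert-butyldimethylsilyloxy)-N-methoxy-N-methylbutanamide | C[C@@H](O[Si](C)(C)C(C)(C)C)CC(=O)N(C)OC | intermediate
10 | benzylic lithium dienolate of 6 (drawn C-lithiated) | [Li]Cc1cc(OCc2ccccc2)cc(OCc2ccccc2)c1C(=O)O[C@H](C)CC=C | intermediate
11 | tetrahedral lithium adduct of 10 and 9 (new centre undefined) | [Li]OC(Cc1cc(OCc2ccccc2)cc(OCc2ccccc2)c1C(=O)O[C@H](C)CC=C)(C[C@@H](C)O[Si](C)(C)C(C)(C)C)N(C)OC | intermediate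
12 | (R)-pent-4-en-2-yl 2,4-bis(benzyloxy)-6-[(R)-4-(tert-butyldimethylsilyloxy)-2-oxopentyl]benzoate | C=CC[C@@H](C)OC(=O)c1c(OCc2ccccc2)cc(OCc2ccccc2)cc1CC(=O)C[C@@H](C)O[Si](C)(C)C(C)(C)C | intermediate
13 | (2R)-4,5-dihydroxypentan-2-yl ester from 12 (C4 epimers) | OCC(O)C[C@@H](C)OC(=O)c1c(OCc2ccccc2)cc(OCc2ccccc2)cc1CC(=O)C[C@@H](C)O[Si](C)(C)C(C)(C)C | intermediate
14 | (R)-4-oxobutan-2-yl 2,4-bis(benzyloxy)-6-[(R)-4-(tert-butyldimethylsilyloxy)-2-oxopentyl]benzoate | O=CC[C@@H](C)OC(=O)c1c(OCc2ccccc2)cc(OCc2ccccc2)cc1CC(=O)C[C@@H](C)O[Si](C)(C)C(C)(C)C | intermediate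
15 | (R)-3-{2,4-bis(benzyloxy)-6-[(R)-4-(tert-butyldimethylsilyloxy)-2-oxopentyl]benzoyloxy}butanoic acid | OC(=O)C[C@@H](C)OC(=O)c1c(OCc2ccccc2)cc(OCc2ccccc2)cc1CC(=O)C[C@@H](C)O[Si](C)(C)C(C)(C)C | intermediate
16 | 5-bromoresorcinol | Oc1cc(O)cc(Br)c1 | starting material
17 | 1,3-bis(benzyloxy)-5-bromobenzene | Brc1cc(OCc2ccccc2)cc(OCc2ccccc2)c1 | intermediate
18 | (R)-propylene oxide | C[C@@H]1CO1 | starting material
19 | 3,5-bis(benzyloxy)phenylmagnesium bromide | Br[Mg]c1cc(OCc2ccccc2)cc(OCc2ccccc2)c1 | intermediate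
20 | (R)-1-[3,5-bis(benzyloxy)phenyl]propan-2-ol | C[C@@H](O)Cc1cc(OCc2ccccc2)cc(OCc2ccccc2)c1 | intermediate
21 | (R)-[1-(3,5-bis(benzyloxy)phenyl)propan-2-yloxy](tert-butyl)dimethylsilane | C[C@@H](O[Si](C)(C)C(C)(C)C)Cc1cc(OCc2ccccc2)cc(OCc2ccccc2)c1 | intermediate
22 | (R)-[1-(3,5-bis(benzyloxy)-2-bromophenyl)propan-2-yloxy](tert-butyl)dimethylsilane | C[C@@H](O[Si](C)(C)C(C)(C)C)Cc1cc(OCc2ccccc2)cc(OCc2ccccc2)c1Br | intermediate
23 | aryllithium from 22 | C[C@@H](O[Si](C)(C)C(C)(C)C)Cc1cc(OCc2ccccc2)cc(OCc2ccccc2)c1[Li] | intermediate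
24 | 2,4-bis(benzyloxy)-6-[(R)-2-(tert-butyldimethylsilyloxy)propyl]benzoic acid | C[C@@H](O[Si](C)(C)C(C)(C)C)Cc1cc(OCc2ccccc2)cc(OCc2ccccc2)c1C(=O)O | intermediate
25 | (R)-pent-4-en-2-yl 2,4-bis(benzyloxy)-6-[(R)-2-(tert-butyldimethylsilyloxy)propyl]benzoate | C[C@@H](O[Si](C)(C)C(C)(C)C)Cc1cc(OCc2ccccc2)cc(OCc2ccccc2)c1C(=O)O[C@H](C)CC=C | intermediate
26 | (2R)-4,5-dihydroxypentan-2-yl ester from 25 (C4 epimers) | C[C@@H](O[Si](C)(C)C(C)(C)C)Cc1cc(OCc2ccccc2)cc(OCc2ccccc2)c1C(=O)O[C@H](C)CC(O)CO | intermediate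
27 | (R)-4-oxobutan-2-yl 2,4-bis(benzyloxy)-6-[(R)-2-(tert-butyldimethylsilyloxy)propyl]benzoate | C[C@@H](O[Si](C)(C)C(C)(C)C)Cc1cc(OCc2ccccc2)cc(OCc2ccccc2)c1C(=O)O[C@H](C)CC=O | intermediate
28 | (R)-3-{2,4-bis(benzyloxy)-6-[(R)-2-(tert-butyldimethylsilyloxy)propyl]benzoyloxy}butanoic acid | C[C@@H](O[Si](C)(C)C(C)(C)C)Cc1cc(OCc2ccccc2)cc(OCc2ccccc2)c1C(=O)O[C@H](C)CC(=O)O | intermediate
29 | benzyl (R)-3-{2,4-bis(benzyloxy)-6-[(R)-2-(tert-butyldimethylsilyloxy)propyl]benzoyloxy}butanoate | C[C@@H](O[Si](C)(C)C(C)(C)C)Cc1cc(OCc2ccccc2)cc(OCc2ccccc2)c1C(=O)O[C@H](C)CC(=O)OCc1ccccc1 | intermediate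
30 | benzyl (R)-3-{2,4-bis(benzyloxy)-6-[(R)-2-hydroxypropyl]benzoyloxy}butanoate | C[C@@H](O)Cc1cc(OCc2ccccc2)cc(OCc2ccccc2)c1C(=O)O[C@H](C)CC(=O)OCc1ccccc1 | intermediate
31 | fully protected tetraester (four OBn, CO2Bn, OTBS) | C[C@H](Cc1cc(OCc2ccccc2)cc(OCc2ccccc2)c1C(=O)O[C@H](C)CC(=O)OCc1ccccc1)OC(=O)C[C@@H](C)OC(=O)c1c(OCc2ccccc2)cc(OCc2ccccc2)cc1CC(=O)C[C@@H](C)O[Si](C)(C)C(C)(C)C | intermediate
32 | penta-benzyl hydroxy ketone | C[C@H](Cc1cc(OCc2ccccc2)cc(OCc2ccccc2)c1C(=O)O[C@H](C)CC(=O)OCc1ccccc1)OC(=O)C[C@@H](C)OC(=O)c1c(OCc2ccccc2)cc(OCc2ccccc2)cc1CC(=O)C[C@@H](C)O | intermediate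
33 | target tetraester acid, all four centres (R) | C[C@H](Cc1cc(O)cc(O)c1C(=O)O[C@H](C)CC(=O)O)OC(=O)C[C@@H](C)OC(=O)c1c(O)cc(O)cc1CC(=O)C[C@@H](C)O | target

## Step count and risks

Total step count: 22.
Longest linear sequence: 13 steps (16 to 33, steps 10 to 22). The ring B branch joins after 6 steps from 3.

Three steps most likely to fail:

**1. Step 7, the Claisen-type acylation.**
- Risk: anion 10 is a strong base. It may enolise 9, with E1cB loss of silanolate. The liberated ketone may also close onto the ester to give an isocoumarin.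
- Fallback: it sets out from 6 (as its anion 10) and from 8, and comes back at 12.
  - Anion 10 is trapped with allyl chloroformate to give the allyl homophthalate diester F1.
  - Ester 8 is saponified (LiOH, THF–H2O) to (R)-3-(tert-butyldimethylsilyloxy)butanoic acid F2. This is turned with 1,1'-carbonyldiimidazole into the acyl imidazole F3.
  - F1 is deprotonated with LiN(SiMe3)2 (THF, -78 °C) to the much less basic arylacetate lithium enolate F4.
  - F4 is C-acylated by F3 in a classical crossed Claisen condensation to give the allyl beta-keto ester F5.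
  - Pd(PPh3)4 (5 mol %, zerovalent palladium) with morpholine in THF at rt removes the allyl group. The resulting beta-keto acid F6 loses CO2 spontaneously to give 12. The homoallylic ester of the pentenyl group does not ionise and stays intact.

**2. Step 14, Br–Li exchange and carboxylation.**
- Risk: aryllithium 23 is crowded and sits next to a benzylic ether CH2, so proton transfer or Wittig-type rearrangement is possible. The step also depends on the regiochemistry of step 13.
- Fallback: it sets out from 21 and comes back at 24, bypassing steps 13 and 14 by electrophilic substitution instead of metalation.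
  - Vilsmeier–Haack formylation (POCl3, DMF, 0 °C to rt) at the same ring position gives the aryl iminium chloride F7.
  - Aqueous NaOAc hydrolyses F7 to 2,4-bis(benzyloxy)-6-[(R)-2-(tert-butyldimethylsilyloxy)propyl]benzaldehyde F8.
  - Pinnick oxidation (NaClO2, NaH2PO4, 2-methyl-2-butene) then delivers 24.

**3. Step 20, the fragment coupling.**
- Risk: the activated beta-aroyloxy acid can eliminate to a crotonate under amine base. Alcohol 30 can lactonise to the dihydroisocoumarin under DMAP.
- Fallback: it sets out from 15 and 30 and comes back at 31, replacing base-mediated acyl transfer by acid-catalysed transfer from an isolable enol ester.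
  - Acid 15 adds to ethoxyacetylene ([RuCl2(p-cymene)]2, 2 mol %, acetone, 0 °C to rt) to give the 1-ethoxyvinyl ester F9.
  - F9 acylates 30 with camphorsulfonic acid (10 mol %) in CH2Cl2 at rt. No base is present at any time.

## Further compounds

F1 | step 7 | (R)-pent-4-en-2-yl 2-[2-(allyloxy)-2-oxoethyl]-4,6-bis(benzyloxy)benzoate | C=CCOC(=O)Cc1cc(OCc2ccccc2)cc(OCc2ccccc2)c1C(=O)O[C@H](C)CC=C
F2 | step 7 | (R)-3-(tert-butyldimethylsilyloxy)butanoic acid | C[C@@H](O[Si](C)(C)C(C)(C)C)CC(=O)O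
F3 | step 7 | (R)-3-(tert-butyldimethylsilyloxy)-1-(imidazol-1-yl)butan-1-one | C[C@@H](O[Si](C)(C)C(C)(C)C)CC(=O)n1ccnc1
F4 | step 7 | lithium enolate of F1 | [Li]OC(OCC=C)=Cc1cc(OCc2ccccc2)cc(OCc2ccccc2)c1C(=O)O[C@H](C)CC=C
F5 | step 7 | allyl beta-keto ester (alpha-centre undefined, keto/enol) | C=CCOC(=O)C(C(=O)C[C@@H](C)O[Si](C)(C)C(C)(C)C)c1cc(OCc2ccccc2)cc(OCc2ccccc2)c1C(=O)O[C@H](C)CC=C
F6 | step 7 | beta-keto acid from F5 | OC(=O)C(C(=O)C[C@@H](C)O[Si](C)(C)C(C)(C)C)c1cc(OCc2ccccc2)cc(OCc2ccccc2)c1C(=O)O[C@H](C)CC=C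
F7 | step 14 | aryl N,N-dimethyliminium chloride from 21 | C[C@@H](O[Si](C)(C)C(C)(C)C)Cc1cc(OCc2ccccc2)cc(OCc2ccccc2)c1C=[N+](C)C.[Cl-]
F8 | step 14 | 2,4-bis(benzyloxy)-6-[(R)-2-(tert-butyldimethylsilyloxy)propyl]benzaldehyde | C[C@@H](O[Si](C)(C)C(C)(C)C)Cc1cc(OCc2ccccc2)cc(OCc2ccccc2)c1C=O
F9 | step 20 | 1-ethoxyvinyl ester of 15 | C=C(OCC)OC(=O)C[C@@H](C)OC(=O)c1c(OCc2ccccc2)cc(OCc2ccccc2)cc1CC(=O)C[C@@H](C)O[Si](C)(C)C(C)(C)C
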